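**Retrosynthetic overview**

1. The target comes from the achiral 7,2',4'-trihydroxy-5'-geranylisoflavone by an enzymatic, (3R)-selective reduction of C2=C3. The only stereocentre is set in the last step on the unprotected compound, so no later step can erode it.
2. The isoflavone core comes from 3-bromo-5-(methoxymethoxy)benzyne and an (E/Z)-2-aryl-3-methoxyacrylic acid. The aryne inserts into the O–C(=O) bond of the carboxyl group (O1–C8a and C4–C4a), then ring C closes (O1–C2) by addition–elimination.
3. Enabling feature: in ring A, C8a and C4a are ortho neighbours carrying O1 and the C4 carbonyl, and both O1 and C4 can come from one carboxyl group whose β-carbon is the masked C2. A bromine at C5, removed afterwards, fixes the regiochemistry.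
4. The acid comes from 4,6-dibromoresorcinol (one bromine to geranyl, the other to glyoxylate, then methoxymethylene Wittig). The aryne precursor comes from 4-(methoxymethoxy)phenol by dibromination, retro-Brook shift and triflation.
5. Ring order: rings A and B are bought as arenes; ring C is the only ring formed (step 9).

Key step: step 9

Abbreviations: geranyl = (2E)-3,7-dimethylocta-2,6-dien-1-yl; MOM = methoxymethyl.
Remark: the 3-methoxyacrylate ester, the derived acid and the ketone formed from it in the flask are used as E/Z mixtures at the enol ether double bond, because both isomers converge in the key step; their SMILES leave that double bond unspecified.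

**Route**

Step 1
Reactants: 1 4,6-dibromoresorcinol
Product: 2 1,5-dibromo-2,4-bis(methoxymethoxy)benzene
Conditions: MOMCl (2.5 equiv), i-Pr2NEt (3 equiv), CH2Cl2, 0 °C → rt
Reagents that add atoms: chloromethyl methyl ether (MOMCl), COCCl
Why: O-alkylation of both phenols (MOM protection) with an amine base is routine, and the MOM groups later stabilise the ortho-aryllithiums by chelation.

Step 2
Reactants: 2 1,5-dibromo-2,4-bis(methoxymethoxy)benzene; 3 geranyl bromide
Product: 5 1-bromo-5-geranyl-2,4-bis(methoxymethoxy)benzene, via aryllithium 4 (not isolated)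
Conditions: n-BuLi (1.0 equiv), THF, −78 °C; then CuBr·SMe2 (10 mol %), 3, −78 °C → 0 °C
Reagents that add atoms: none
Why: Bromine–lithium exchange at one of two equivalent C–Br bonds (a second exchange on the anion is much slower), followed by copper-catalysed SN2 allylic alkylation, should give the linear geranyl arene with the E double bond of 3 untouched.

Step 3
Reactants: 5 1-bromo-5-geranyl-2,4-bis(methoxymethoxy)benzene
Product: 7 methyl 2-[5-geranyl-2,4-bis(methoxymethoxy)phenyl]-2-oxoacetate, via aryllithium 6 (not isolated)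
Conditions: n-BuLi (1.05 equiv), THF, −78 °C; cannulate into dimethyl oxalate (3 equiv), THF, −78 °C; aq. NH4Cl
Reagents that add atoms: dimethyl oxalate, COC(=O)C(=O)OC
Why: Acylation of the aryllithium with excess oxalate by inverse addition should stop at the α-keto ester, because the tetrahedral adduct is stable at −78 °C.

Step 4
Reactants: 7 methyl 2-[5-geranyl-2,4-bis(methoxymethoxy)phenyl]-2-oxoacetate
Product: 8 methyl (E/Z)-2-[5-geranyl-2,4-bis(methoxymethoxy)phenyl]-3-methoxyprop-2-enoate
Conditions: Ph3P(CH2OMe)Cl (1.5 equiv), KOt-Bu (1.45 equiv), THF, 0 °C; then 7, 0 °C → rt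
Reagents that add atoms: (methoxymethyl)triphenylphosphonium chloride, COC[P+](c1ccccc1)(c1ccccc1)c1ccccc1.[Cl-]
Why: Wittig olefination of the ketone carbonyl (far more electrophilic than the ester) with the methoxymethylene ylide is the standard entry to 2-aryl-3-methoxyacrylates, and the E/Z outcome does not matter here.

Step 5
Reactants: 8 methyl (E/Z)-2-[5-geranyl-2,4-bis(methoxymethoxy)phenyl]-3-methoxyprop-2-enoate
Product: 9 (E/Z)-2-[5-geranyl-2,4-bis(methoxymethoxy)phenyl]-3-methoxyprop-2-enoic acid
Conditions: LiOH·H2O (3 equiv), THF/MeOH/H2O, 40 °C; then 1 M HCl to pH 4 at 0 °C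
Reagents that add atoms: lithium hydroxide, [Li+].[OH-]
Why: Saponification of the methyl ester leaves the MOM ethers and the enol ether untouched, and a brief cold acidification to pH 4 should free the acid without hydrolysing the acetals.

Step 6
Reactants: 10 4-(methoxymethoxy)phenol
Product: 11 2,6-dibromo-4-(methoxymethoxy)phenol
Conditions: NBS (2.05 equiv), i-Pr2NH (10 mol %), CH2Cl2, 0 °C
Reagents that add atoms: N-bromosuccinimide, O=C1CCC(=O)N1Br
Why: Amine-catalysed electrophilic bromination with NBS goes to both positions ortho to the free hydroxyl (para is blocked) under non-acidic conditions that spare the MOM ether.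

Step 7
Reactants: 11 2,6-dibromo-4-(methoxymethoxy)phenol
Product: 12 [2,6-dibromo-4-(methoxymethoxy)phenoxy]trimethylsilane
Conditions: HMDS (0.7 equiv), THF, 70 °C; concentrate
Reagents that add atoms: hexamethyldisilazane, C[Si](C)(C)N[Si](C)(C)C
Why: O-silylation of the hindered, acidic phenol with HMDS gives only ammonia as by-product, so the crude silyl ether can be used directly.

Step 8
Reactants: 12 [2,6-dibromo-4-(methoxymethoxy)phenoxy]trimethylsilane
Product: 15 2-bromo-4-(methoxymethoxy)-6-(trimethylsilyl)phenyl triflate, via aryllithium 13 (not isolated), via lithium phenoxide 14 (not isolated)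
Conditions: n-BuLi (1.1 equiv), THF, −78 °C; then Tf2O (1.2 equiv), −78 °C → 0 °C
Reagents that add atoms: trifluoromethanesulfonic anhydride, O=S(=O)(OS(=O)(=O)C(F)(F)F)C(F)(F)F
Why: Bromine–lithium exchange (the two bromines are equivalent) triggers the retro-Brook 1,3 O→C silyl shift, and the resulting ortho-silyl phenoxide is trapped with Tf2O, the standard entry to ortho-silylaryl triflates.

Step 9
Reactants: 9 (E/Z)-2-[5-geranyl-2,4-bis(methoxymethoxy)phenyl]-3-methoxyprop-2-enoic acid; 15 2-bromo-4-(methoxymethoxy)-6-(trimethylsilyl)phenyl triflate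
Product: 18 5-bromo-3-[5-geranyl-2,4-bis(methoxymethoxy)phenyl]-7-(methoxymethoxy)chromen-4-one, via 3-bromo-5-(methoxymethoxy)benzyne 16 (not isolated), via ortho-hydroxyaryl ketone 17 (not isolated)
Conditions: 9 (1 equiv), 15 (2 equiv), CsF (5 equiv), THF, 110 °C, sealed tube
Reagents that add atoms: none
Why: Fluoride converts 15 into aryne 16; the carboxylate oxygen of 9 adds to the aryne carbon remote from bromine (future C8a), the aryl anion formed at the bromine-flanked carbon (future C4a) attacks the carbonyl of the aryl ester just created (4-exo-trig, benzoxetene alkoxide), and ring opening gives the ortho-acyl phenoxide of 17, so that O1–C8a and C4–C4a arise by net insertion of the aryne into the O–C(=O) bond of the acid. The closest known reaction type is the aryne insertion into the C–O bond of carboxylic acids, which with α,β-unsaturated acids runs on by conjugate ring closure to chroman-4-ones. Ring C then closes by 6-endo-trig oxa-Michael addition of the phenoxide to the β-methoxy enone and loss of methoxide, which should give the chromone directly. No stereocentre is formed, and because the addition–elimination passes through a freely rotating enolate, both enol ether isomers of 9 converge on 18. The step needs attack at one aryne carbon only, which the bromine secures (aryne distortion and inductive stabilisation of the ortho anion send the nucleophile to the distal carbon and override the weak opposite bias of the methoxymethoxy group); it also needs acyl transfer to outrun bromide loss and protonation of the aryl anion, which the adjacent ester carbonyl of the s-trans aryl ester (β-carbon held away, so 1,2- and not 1,4-attack) should favour.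

Step 10
Reactants: 18 5-bromo-3-[5-geranyl-2,4-bis(methoxymethoxy)phenyl]-7-(methoxymethoxy)chromen-4-one
Product: 19 3-[5-geranyl-2,4-bis(methoxymethoxy)phenyl]-7-(methoxymethoxy)chromen-4-one
Conditions: Pd(OAc)2 (5 mol %), PPh3 (20 mol %), HCO2H (3 equiv), Et3N (4 equiv), DMF, 80 °C
Reagents that add atoms: none
Why: Palladium-catalysed transfer hydrodebromination (oxidative addition of the carbonyl-activated C–Br bond to zerovalent palladium, formate as hydride donor) should leave the trisubstituted alkenes, the chromone and the MOM ethers untouched in the buffered medium.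

Step 11
Reactants: 19 3-[5-geranyl-2,4-bis(methoxymethoxy)phenyl]-7-(methoxymethoxy)chromen-4-one
Product: 20 3-(5-geranyl-2,4-dihydroxyphenyl)-7-hydroxychromen-4-one
Conditions: 3 M aq. HCl/MeOH (1:5), 45 °C
Reagents that add atoms: none
Why: Acid-catalysed transacetalisation to methanol cleaves the three aryl MOM ethers while no stereocentre is yet present, and the mild temperature is chosen to avoid acid-mediated cyclisation of the geranyl chain onto the neighbouring hydroxyl.

Step 12
Reactants: 20 3-(5-geranyl-2,4-dihydroxyphenyl)-7-hydroxychromen-4-one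
Product: 21 (3R)-3-(5-geranyl-2,4-dihydroxyphenyl)-7-hydroxychroman-4-one
Conditions: recombinant isoflavone reductase (NADPH-dependent 2'-hydroxyisoflavone reductase, cell-free extract), NADP+ (cat.), D-glucose, glucose dehydrogenase, KPi buffer pH 7.0, 5% DMSO, 30 °C
Reagents that add atoms: none
Why: Enzymes of the isoflavone reductase class deliver hydride from NADPH to C2 and a proton to one face of C3 of 2'-hydroxyisoflavones to give (3R)-isoflavanones; 20 carries the 2'-hydroxyl these enzymes require and the 7,2',4'-trihydroxy pattern of their natural substrates, so the enzyme should set C3 as R at neutral pH, where the enolisable centre is not scrambled.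

**Compound list**

1 | 4,6-dibromoresorcinol (4,6-dibromobenzene-1,3-diol) | Oc1cc(O)c(Br)cc1Br | starting material
2 | 1,5-dibromo-2,4-bis(methoxymethoxy)benzene | COCOc1cc(OCOC)c(Br)cc1Br | intermediate
3 | geranyl bromide ((2E)-1-bromo-3,7-dimethylocta-2,6-diene) | CC(C)=CCC/C(C)=C/CBr | starting material
4 | [5-bromo-2,4-bis(methoxymethoxy)phenyl]lithium | [Li]c1cc(Br)c(OCOC)cc1OCOC | intermediate (not isolated)
5 | 1-bromo-5-geranyl-2,4-bis(methoxymethoxy)benzene | CC(C)=CCC/C(C)=C/Cc1cc(Br)c(OCOC)cc1OCOC | intermediate
6 | [5-geranyl-2,4-bis(methoxymethoxy)phenyl]lithium | CC(C)=CCC/C(C)=C/Cc1cc([Li])c(OCOC)cc1OCOC | intermediate (not isolated)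
7 | methyl 2-[5-geranyl-2,4-bis(methoxymethoxy)phenyl]-2-oxoacetate | CC(C)=CCC/C(C)=C/Cc1cc(C(=O)C(=O)OC)c(OCOC)cc1OCOC | intermediate
8 | methyl (E/Z)-2-[5-geranyl-2,4-bis(methoxymethoxy)phenyl]-3-methoxyprop-2-enoate | CC(C)=CCC/C(C)=C/Cc1cc(C(=COC)C(=O)OC)c(OCOC)cc1OCOC | intermediate
9 | (E/Z)-2-[5-geranyl-2,4-bis(methoxymethoxy)phenyl]-3-methoxyprop-2-enoic acid | CC(C)=CCC/C(C)=C/Cc1cc(C(=COC)C(=O)O)c(OCOC)cc1OCOC | intermediate
10 | 4-(methoxymethoxy)phenol | COCOc1ccc(O)cc1 | starting material
11 | 2,6-dibromo-4-(methoxymethoxy)phenol | COCOc1cc(Br)c(O)c(Br)c1 | intermediate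
12 | [2,6-dibromo-4-(methoxymethoxy)phenoxy]trimethylsilane | COCOc1cc(Br)c(O[Si](C)(C)C)c(Br)c1 | intermediate
13 | [3-bromo-5-(methoxymethoxy)-2-(trimethylsilyloxy)phenyl]lithium | COCOc1cc(Br)c(O[Si](C)(C)C)c([Li])c1 | intermediate (not isolated)
14 | lithium 2-bromo-4-(methoxymethoxy)-6-(trimethylsilyl)phenoxide | COCOc1cc(Br)c([O-])c([Si](C)(C)C)c1.[Li+] | intermediate (not isolated)
15 | 2-bromo-4-(methoxymethoxy)-6-(trimethylsilyl)phenyl trifluoromethanesulfonate | COCOc1cc(Br)c(OS(=O)(=O)C(F)(F)F)c([Si](C)(C)C)c1 | intermediate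
16 | 3-bromo-5-(methoxymethoxy)benzyne | COCOC1=CC#CC(Br)=C1 | intermediate (not isolated)
17 | (E/Z)-1-[2-bromo-6-hydroxy-4-(methoxymethoxy)phenyl]-2-[5-geranyl-2,4-bis(methoxymethoxy)phenyl]-3-methoxyprop-2-en-1-one | CC(C)=CCC/C(C)=C/Cc1cc(C(=COC)C(=O)c2c(O)cc(OCOC)cc2Br)c(OCOC)cc1OCOC | intermediate (not isolated)
18 | 5-bromo-3-[5-geranyl-2,4-bis(methoxymethoxy)phenyl]-7-(methoxymethoxy)chromen-4-one | CC(C)=CCC/C(C)=C/Cc1cc(-c2coc3cc(OCOC)cc(Br)c3c2=O)c(OCOC)cc1OCOC | intermediate
19 | 3-[5-geranyl-2,4-bis(methoxymethoxy)phenyl]-7-(methoxymethoxy)chromen-4-one | CC(C)=CCC/C(C)=C/Cc1cc(-c2coc3cc(OCOC)ccc3c2=O)c(OCOC)cc1OCOC | intermediate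
20 | 3-(5-geranyl-2,4-dihydroxyphenyl)-7-hydroxychromen-4-one | CC(C)=CCC/C(C)=C/Cc1cc(-c2coc3cc(O)ccc3c2=O)c(O)cc1O | intermediate
21 | (3R)-3-(5-geranyl-2,4-dihydroxyphenyl)-7-hydroxychroman-4-one | CC(C)=CCC/C(C)=C/Cc1cc([C@@H]2COc3cc(O)ccc3C2=O)c(O)cc1O | target

**Step count and risks**

Total step count: 12. Longest linear sequence: 9 (steps 1–5, then 9–12).

Steps most likely to fail:

Step 9. The aryl anion formed next to bromine may expel bromide (a second aryne) or be protonated (plain aryl ester) before the acyl shift, and attack at the other aryne carbon would put the oxygen in the wrong position. The fallback abandons the aryne and sets out from 5 and commercial 2,4-dihydroxyacetophenone. Compound 5 is converted by bromine–lithium exchange (n-BuLi) and 2-isopropoxy-4,4,5,5-tetramethyl-1,3,2-dioxaborolane into 2-[5-geranyl-2,4-bis(methoxymethoxy)phenyl]-4,4,5,5-tetramethyl-1,3,2-dioxaborolane F1. The acetophenone is protected with MOMCl at the non-chelated hydroxyl to give 1-[2-hydroxy-4-(methoxymethoxy)phenyl]ethanone F2, condensed with DMF dimethyl acetal to the enaminone (E)-3-(dimethylamino)-1-[2-hydroxy-4-(methoxymethoxy)phenyl]prop-2-en-1-one F3, and cyclised with iodine to 3-iodo-7-(methoxymethoxy)chromen-4-one F4. Suzuki–Miyaura coupling of F1 with F4 (Pd(dppf)Cl2, K2CO3, dioxane/H2O) gives 19, where the route is rejoined.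

Step 12. The enzyme may not turn over because the geranyl chain is not accommodated in the active site, or slow enolisation in the buffer may erode the configuration during a long reaction. The fallback sets out from 19. Conjugate reduction with L-Selectride (THF, −78 °C) should give the racemic 3-[5-geranyl-2,4-bis(methoxymethoxy)phenyl]-7-(methoxymethoxy)chroman-4-one F5. Asymmetric transfer hydrogenation under dynamic kinetic resolution (RuCl[(R,R)-TsDPEN](p-cymene), HCO2H/Et3N; C3 epimerises while one enantiomer is reduced faster) should funnel it into the cis-(3R,4R)-configured 3-[5-geranyl-2,4-bis(methoxymethoxy)phenyl]-7-(methoxymethoxy)chroman-4-ol F6; the (R,R) catalyst is expected by analogy with simple chroman-4-ones to give the 4R alcohol. Dess–Martin oxidation then returns the ketone as (3R)-3-[5-geranyl-2,4-bis(methoxymethoxy)phenyl]-7-(methoxymethoxy)chroman-4-one F7. MOM removal as in step 11, at lower temperature, comes back to the route at 21.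

Step 5. Hydrolysis of the hindered, vinylogous ester may be slow, so that conjugate attack of hydroxide with loss of the β-methoxy group competes. The fallback sets out from 7 and reverses the order of events. The much more reactive α-keto ester is saponified first (LiOH, THF/H2O, 0 °C) to 2-[5-geranyl-2,4-bis(methoxymethoxy)phenyl]-2-oxoacetic acid F8. Its carboxylate is then olefinated with an excess of the methoxymethylene ylide (Ph3P(CH2OMe)Cl, KOt-Bu, THF), which comes back to the route at 9 without any ester hydrolysis after the enol ether is in place.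

**Further compounds**

F1 | step 9 | 2-[5-geranyl-2,4-bis(methoxymethoxy)phenyl]-4,4,5,5-tetramethyl-1,3,2-dioxaborolane | CC(C)=CCC/C(C)=C/Cc1cc(B2OC(C)(C)C(C)(C)O2)c(OCOC)cc1OCOC
F2 | step 9 | 1-[2-hydroxy-4-(methoxymethoxy)phenyl]ethanone | CC(=O)c1ccc(OCOC)cc1O
F3 | step 9 | (E)-3-(dimethylamino)-1-[2-hydroxy-4-(methoxymethoxy)phenyl]prop-2-en-1-one | CN(C)/C=C/C(=O)c1ccc(OCOC)cc1O
F4 | step 9 | 3-iodo-7-(methoxymethoxy)chromen-4-one | COCOc1ccc2c(c1)occ(I)c2=O
F5 | step 12 | racemic 3-[5-geranyl-2,4-bis(methoxymethoxy)phenyl]-7-(methoxymethoxy)chroman-4-one | CC(C)=CCC/C(C)=C/Cc1cc(C2COc3cc(OCOC)ccc3C2=O)c(OCOC)cc1OCOC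
F6 | step 12 | (3R,4R)-3-[5-geranyl-2,4-bis(methoxymethoxy)phenyl]-7-(methoxymethoxy)chroman-4-ol | CC(C)=CCC/C(C)=C/Cc1cc([C@@H]2COc3cc(OCOC)ccc3[C@@H]2O)c(OCOC)cc1OCOC
F7 | step 12 | (3R)-3-[5-geranyl-2,4-bis(methoxymethoxy)phenyl]-7-(methoxymethoxy)chroman-4-one | CC(C)=CCC/C(C)=C/Cc1cc([C@@H]2COc3cc(OCOC)ccc3C2=O)c(OCOC)cc1OCOC
F8 | step 5 | 2-[5-geranyl-2,4-bis(methoxymethoxy)phenyl]-2-oxoacetic acid | CC(C)=CCC/C(C)=C/Cc1cc(C(=O)C(=O)O)c(OCOC)cc1OCOC
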